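**Plan**
- Euchrenone b2 (22) has no stereocentre. Ring C is cut at O1–C2 and C2–C3 (one carbon from an amide acetal) and then at C4–C4a, leaving a ring A aryllithium and a ring B arylacetic Weinreb amide.
- Ring B is cut at C5'–C6' and C2'–C3' into the kinetic silyl enol ether of 6-methylhept-5-en-2-one and dimethyl 2-(methoxymethylene)succinate. Ring A goes back to phloroglucinol and prenyl bromide.
- Enabling feature: C5', C4' and C3' of ring B are C1, C2 and C3 of 6-methylhept-5-en-2-one, and the C3' prenyl group is C4–C7 of that ketone with its 6-methyl. The prenyl group therefore lies between the two ring B oxygens (ketone oxygen at C4', ester carbonyl oxygen at C2') by construction.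
- Forward order: ring B by [3+3] benzannulation (steps 1–3), protection and amide formation (4–5), ring A by two lithiation–prenylations (6–8), union to the deoxybenzoin (9), one-carbon insertion (10), deprotection with closure of ring C (11).
- Stereochemistry: none to set. The E geometry of 7 is lost in step 3, and every prenyl alkene carries two identical methyl termini.

Key step: step 3

Remark: isoflavone numbering is used (ring A C5–C8, ring C O1–C4, ring B primed); prenyl is 3-methylbut-2-en-1-yl and MOM is methoxymethyl. Enone diester 8 is assumed to form as a mixture of alkene isomers that interconvert under methoxide, so its SMILES carries no alkene geometry.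

**Step 1**
Reactants: 1 sulcatone (6-methylhept-5-en-2-one)
Product: 3 trimethyl[(6-methylhepta-1,5-dien-2-yl)oxy]silane, via lithium enolate 2 (not isolated)
Conditions: LiN(i-Pr)2, THF, −78 °C; then Me3SiCl, −78 °C to 0 °C; distil
Reagents that add atoms: chlorotrimethylsilane, C[Si](C)(C)Cl
Why: Kinetic deprotonation by the hindered lithium amide at low temperature removes a methyl proton in preference to a C3 methylene proton, and O-silylation of lithium enolate 2 fixes this regiochemistry as the terminal silyl enol ether (kinetic enolate trapping).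

**Step 2**
Reactants: 4 dimethyl succinate; 5 methyl formate
Product: 7 dimethyl (E)-2-(methoxymethylidene)butanedioate, via sodium enolate 6 (not isolated)
Conditions: NaH, THF, 0 °C to 25 °C; then Me2SO4, DMF, 25 °C
Reagents that add atoms: dimethyl sulfate, COS(=O)(=O)OC
Why: A crossed Claisen condensation with the non-enolisable formate gives the stabilised sodium enolate of the formyl diester, whose oxygen terminus is methylated by the hard electrophile in a dipolar aprotic medium to the (E)-3-methoxyacrylate, the usual outcome of this formylation–O-methylation sequence.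

**Step 3**
Reactants: 3 trimethyl[(6-methylhepta-1,5-dien-2-yl)oxy]silane; 7 dimethyl (E)-2-(methoxymethylidene)butanedioate
Product: 9 methyl 2-[2,4-dihydroxy-3-(3-methylbut-2-en-1-yl)phenyl]acetate, via enone diester 8 (not isolated)
Conditions: TiCl4 (1.1 equiv), CH2Cl2, −78 °C to −40 °C; then NaOMe (8 equiv), MeOH, −40 °C to 25 °C; aq. citric acid to pH 5
Reagents that add atoms: none
Why: Proposed new method: TiCl4 binds the conjugated ester of 7 and makes its methoxymethylene carbon a vinylogous dialkoxycarbenium centre that the terminal carbon of silyl enol ether 3 attacks (Mukaiyama–Michael addition), and loss of the methoxy group to titanium then gives enone diester 8 with the C5'–C6' bond in place. The excess NaOMe first turns the titanium chlorides into Ti(OMe)4 and NaCl and then equilibrates 8 through its dienolate, so that the alkene geometry is mobile and the enolate at the prenyl-bearing methylene can reach the conjugated ester carbonyl, where a Claisen (Dieckmann-type) acyl substitution forms C2'–C3' and closes ring B in the 6-exo-trig mode. The 2-substituted cyclohexene-1,3-dione so formed should tautomerise at once to the resorcinol, an irreversible sink that also empties the reversible five-membered Claisen and aldol closures open to the dienolate. The closest known reaction types are TiCl4-mediated formal [3+3] cyclisations of silyl enol ethers with 3-alkoxy enones and 3-alkoxyacrylates and the Michael–Claisen synthesis of cyclohexane-1,3-diones and resorcinols from ketones and acrylates. No stereocentre is formed; the selectivity needed is that the methyl carbon adds first and the prenyl-bearing methylene acylates second, which the kinetic enol ether 3 and the fact that only this closure gives a six-membered ring able to aromatise both secure.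

**Step 4**
Reactants: 9 methyl 2-[2,4-dihydroxy-3-(3-methylbut-2-en-1-yl)phenyl]acetate
Product: 10 methyl 2-[2,4-bis(methoxymethoxy)-3-(3-methylbut-2-en-1-yl)phenyl]acetate
Conditions: MOMCl, i-Pr2NEt, Bu4NI (cat.), CH2Cl2, 0 °C to 40 °C
Reagents that add atoms: chloromethyl methyl ether, COCCl
Why: O-Alkylation of both phenols by the reactive chloromethyl ether under amine base (MOM protection) leaves the ester untouched and caps the ortho-hydroxy group before it can lactonise onto the ester.

**Step 5**
Reactants: 10 methyl 2-[2,4-bis(methoxymethoxy)-3-(3-methylbut-2-en-1-yl)phenyl]acetate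
Product: 11 2-[2,4-bis(methoxymethoxy)-3-(3-methylbut-2-en-1-yl)phenyl]-N-methoxy-N-methylacetamide
Conditions: MeNH(OMe)·HCl, i-PrMgCl, THF, −20 °C to 0 °C
Reagents that add atoms: N,O-dimethylhydroxylamine hydrochloride, CNOC.Cl
Why: The magnesium amide formed from the hydroxylamine salt and i-PrMgCl should effect aminolysis of the methyl ester faster than enolisation, the standard conversion of an ester into a Weinreb amide.

**Step 6**
Reactants: 12 phloroglucinol (benzene-1,3,5-triol)
Product: 13 1,3,5-tris(methoxymethoxy)benzene
Conditions: NaH, MOMCl, DMF, 0 °C to 25 °C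
Reagents that add atoms: chloromethyl methyl ether, COCCl
Why: Exhaustive O-alkylation of the triphenoxide by the hard chloromethyl ether (Williamson etherification) gives the tris-acetal, in which every ring hydrogen lies between two directing groups.

**Step 7**
Reactants: 13 1,3,5-tris(methoxymethoxy)benzene; 14 prenyl bromide (1-bromo-3-methylbut-2-ene)
Product: 16 1,3,5-tris(methoxymethoxy)-2-(3-methylbut-2-en-1-yl)benzene, via aryllithium 15 (not isolated)
Conditions: n-BuLi, THF, 0 °C; then 14, −78 °C to 25 °C
Reagents that add atoms: none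
Why: Directed ortho-metalation at a carbon flanked by two chelating OMOM groups gives aryllithium 15, which is alkylated at the primary carbon of the allylic bromide in an SN2 reaction.

**Step 8**
Reactants: 16 1,3,5-tris(methoxymethoxy)-2-(3-methylbut-2-en-1-yl)benzene; 14 prenyl bromide
Product: 18 1,3,5-tris(methoxymethoxy)-2,4-bis(3-methylbut-2-en-1-yl)benzene, via aryllithium 17 (not isolated)
Conditions: n-BuLi, THF, 0 °C; then 14, −78 °C to 25 °C
Reagents that add atoms: none
Why: A second directed ortho-metalation at either of the two equivalent remaining positions, each again flanked by two OMOM groups, followed by SN2 alkylation with prenyl bromide should install the second prenyl group.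

**Step 9**
Reactants: 18 1,3,5-tris(methoxymethoxy)-2,4-bis(3-methylbut-2-en-1-yl)benzene; 11 2-[2,4-bis(methoxymethoxy)-3-(3-methylbut-2-en-1-yl)phenyl]-N-methoxy-N-methylacetamide
Product: 20 2-[2,4-bis(methoxymethoxy)-3-(3-methylbut-2-en-1-yl)phenyl]-1-[2,4,6-tris(methoxymethoxy)-3,5-bis(3-methylbut-2-en-1-yl)phenyl]ethan-1-one, via aryllithium 19 (not isolated)
Conditions: n-BuLi, THF, 0 °C; then 11, −78 °C to 0 °C; aq. NH4Cl
Reagents that add atoms: none
Why: Directed ortho-metalation of the last ring hydrogen gives aryllithium 19, which adds to the Weinreb amide to form a chelated tetrahedral intermediate that collapses to the ketone only on work-up, so the C4–C4a bond forms without over-addition (Weinreb ketone synthesis).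

**Step 10**
Reactants: 20 the penta-MOM deoxybenzoin
Product: 21 (E)-2-[2,4-bis(methoxymethoxy)-3-(3-methylbut-2-en-1-yl)phenyl]-3-(dimethylamino)-1-[2,4,6-tris(methoxymethoxy)-3,5-bis(3-methylbut-2-en-1-yl)phenyl]prop-2-en-1-one
Conditions: Me2NCH(OMe)2, toluene, 100 °C
Reagents that add atoms: N,N-dimethylformamide dimethyl acetal, COC(OC)N(C)C
Why: Condensation of the methylene activated by both the ketone and the aryl group with the amide acetal (enaminone formation) supplies the future C2 carbon under neutral conditions that leave the acetals and prenyl groups untouched.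

**Step 11**
Reactants: 21 the penta-MOM enaminone
Product: 22 euchrenone b2, 3-[2,4-dihydroxy-3-(3-methylbut-2-en-1-yl)phenyl]-5,7-dihydroxy-6,8-bis(3-methylbut-2-en-1-yl)-4H-chromen-4-one
Conditions: HCl (3 M aq.), MeOH, 25 °C to 45 °C
Reagents that add atoms: none
Why: Acid-catalysed acetal cleavage frees the phenols, and either ortho-hydroxy group of the symmetric ring A adds to the protonated enaminone in a 6-endo-trig addition–elimination with loss of dimethylamine to close ring C, while the 5-endo attack of the ring B hydroxyl is geometrically disfavoured (enaminone route to chromones).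

**Compound list**
1 | sulcatone, 6-methylhept-5-en-2-one | CC(=O)CCC=C(C)C | starting material
2 | lithium 6-methylhepta-1,5-dien-2-olate | C=C([O-])CCC=C(C)C.[Li+] | intermediate
3 | trimethyl[(6-methylhepta-1,5-dien-2-yl)oxy]silane | C=C(O[Si](C)(C)C)CCC=C(C)C | intermediate
4 | dimethyl succinate | COC(=O)CCC(=O)OC | starting material
5 | methyl formate | COC=O | starting material
6 | sodium enolate of dimethyl 2-formylbutanedioate (enolate geometry not defined) | [Na+].[O-]C=C(CC(=O)OC)C(=O)OC | intermediate
7 | dimethyl (E)-2-(methoxymethylidene)butanedioate | CO/C=C(\CC(=O)OC)C(=O)OC | intermediate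
8 | dimethyl 2-(7-methyl-3-oxooct-6-en-1-ylidene)butanedioate (mixture of alkene isomers) | COC(=O)CC(=CCC(=O)CCC=C(C)C)C(=O)OC | intermediate
9 | methyl 2-[2,4-dihydroxy-3-(3-methylbut-2-en-1-yl)phenyl]acetate | COC(=O)Cc1ccc(O)c(CC=C(C)C)c1O | intermediate
10 | methyl 2-[2,4-bis(methoxymethoxy)-3-(3-methylbut-2-en-1-yl)phenyl]acetate | COCOc1ccc(CC(=O)OC)c(OCOC)c1CC=C(C)C | intermediate
11 | 2-[2,4-bis(methoxymethoxy)-3-(3-methylbut-2-en-1-yl)phenyl]-N-methoxy-N-methylacetamide | COCOc1ccc(CC(=O)N(C)OC)c(OCOC)c1CC=C(C)C | intermediate
12 | phloroglucinol, benzene-1,3,5-triol | Oc1cc(O)cc(O)c1 | starting material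
13 | 1,3,5-tris(methoxymethoxy)benzene | COCOc1cc(OCOC)cc(OCOC)c1 | intermediate
14 | prenyl bromide, 1-bromo-3-methylbut-2-ene | CC(C)=CCBr | starting material
15 | [2,4,6-tris(methoxymethoxy)phenyl]lithium | [Li]c1c(OCOC)cc(OCOC)cc1OCOC | intermediate
16 | 1,3,5-tris(methoxymethoxy)-2-(3-methylbut-2-en-1-yl)benzene | COCOc1cc(OCOC)c(CC=C(C)C)c(OCOC)c1 | intermediate
17 | [2,4,6-tris(methoxymethoxy)-3-(3-methylbut-2-en-1-yl)phenyl]lithium | [Li]c1c(OCOC)cc(OCOC)c(CC=C(C)C)c1OCOC | intermediate
18 | 1,3,5-tris(methoxymethoxy)-2,4-bis(3-methylbut-2-en-1-yl)benzene | COCOc1cc(OCOC)c(CC=C(C)C)c(OCOC)c1CC=C(C)C | intermediate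
19 | [2,4,6-tris(methoxymethoxy)-3,5-bis(3-methylbut-2-en-1-yl)phenyl]lithium | [Li]c1c(OCOC)c(CC=C(C)C)c(OCOC)c(CC=C(C)C)c1OCOC | intermediate
20 | 2-[2,4-bis(methoxymethoxy)-3-(3-methylbut-2-en-1-yl)phenyl]-1-[2,4,6-tris(methoxymethoxy)-3,5-bis(3-methylbut-2-en-1-yl)phenyl]ethan-1-one | COCOc1ccc(CC(=O)c2c(OCOC)c(CC=C(C)C)c(OCOC)c(CC=C(C)C)c2OCOC)c(OCOC)c1CC=C(C)C | intermediate
21 | (E)-2-[2,4-bis(methoxymethoxy)-3-(3-methylbut-2-en-1-yl)phenyl]-3-(dimethylamino)-1-[2,4,6-tris(methoxymethoxy)-3,5-bis(3-methylbut-2-en-1-yl)phenyl]prop-2-en-1-one | CN(C)/C=C(\c1ccc(OCOC)c(CC=C(C)C)c1OCOC)C(=O)c1c(OCOC)c(CC=C(C)C)c(OCOC)c(CC=C(C)C)c1OCOC | intermediate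
22 | euchrenone b2, 3-[2,4-dihydroxy-3-(3-methylbut-2-en-1-yl)phenyl]-5,7-dihydroxy-6,8-bis(3-methylbut-2-en-1-yl)-4H-chromen-4-one | CC(C)=CCc1c(O)ccc(-c2coc3c(CC=C(C)C)c(O)c(CC=C(C)C)c(O)c3c2=O)c1O | target

**Step count**
Total: 11 steps. Longest linear sequence: 7 steps (step 1 or step 2, then steps 3, 4, 5, 9, 10, 11); the ring A branch (steps 6–8) joins at step 9.

**Steps most likely to fail**

Step 3. The conjugate addition may stall because the methoxy donor deactivates the acrylate, the Lewis acid may attack the trisubstituted alkene, and under methoxide the dienolate may be diverted into five-membered Claisen or aldol closures. The ortho-hydroxy ester may also lactonise on acidification. The fallback gives up the benzannulation and builds the same ring B ester by known arene chemistry; it sets out from prenyl bromide 14 and returns at 10. Resorcinol is protected with MOMCl and NaH to 1,3-bis(methoxymethoxy)benzene F1. Lithiation between the two OMOM groups with n-BuLi gives [2,6-bis(methoxymethoxy)phenyl]lithium F2, which is alkylated with 14 to 1,3-bis(methoxymethoxy)-2-(3-methylbut-2-en-1-yl)benzene F3. A second directed lithiation (n-BuLi, TMEDA) gives [2,4-bis(methoxymethoxy)-3-(3-methylbut-2-en-1-yl)phenyl]lithium F4, and an iodine quench gives 1-iodo-2,4-bis(methoxymethoxy)-3-(3-methylbut-2-en-1-yl)benzene F5. Negishi-type coupling of F5 with the Reformatsky reagent BrZnCH2CO2Me under a zerovalent palladium catalyst (Pd(dba)2, XPhos, THF, 60 °C) should then give 10, and the route continues with step 5.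

Step 9. The hindered, doubly flanked aryllithium may act as a base and remove a benzylic proton next to the amide carbonyl instead of adding to it, returning both partners on work-up. The fallback replaces acylation by addition of a non-basic organocerium to an aldehyde followed by oxidation; it sets out from 10 and returns at 20. Ester 10 is reduced with i-Bu2AlH (toluene, −78 °C) to 2-[2,4-bis(methoxymethoxy)-3-(3-methylbut-2-en-1-yl)phenyl]acetaldehyde F6. Aryllithium 19, made from 18 as in step 9, is transmetalated with CeCl3 to dichloro[2,4,6-tris(methoxymethoxy)-3,5-bis(3-methylbut-2-en-1-yl)phenyl]cerium F7. Addition of F7 to F6 at −78 °C should give racemic 2-[2,4-bis(methoxymethoxy)-3-(3-methylbut-2-en-1-yl)phenyl]-1-[2,4,6-tris(methoxymethoxy)-3,5-bis(3-methylbut-2-en-1-yl)phenyl]ethan-1-ol F8, and oxidation of F8 with Dess–Martin periodinane (NaHCO3, CH2Cl2) gives 20.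

Step 11. During the exposure to protic acid needed to cleave five acetals, the prenyl groups may cyclise onto neighbouring free phenols or add methanol or HCl across their double bonds. The fallback inverts the order, deprotecting without protic acid and closing ring C under base; it sets out from 20 and returns at 22. The acetals of 20 are cleaved with ZnBr2 and n-PrSH (CH2Cl2, 0 °C) to 2-[2,4-dihydroxy-3-(3-methylbut-2-en-1-yl)phenyl]-1-[2,4,6-trihydroxy-3,5-bis(3-methylbut-2-en-1-yl)phenyl]ethan-1-one F9. Condensation of F9 with triethyl orthoformate in pyridine with piperidine at 110 °C, the classical basic closure of 2-hydroxydeoxybenzoins to isoflavones, should then give 22.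

**Further compounds**
F1 | step 3 | 1,3-bis(methoxymethoxy)benzene | COCOc1cccc(OCOC)c1
F2 | step 3 | [2,6-bis(methoxymethoxy)phenyl]lithium | [Li]c1c(OCOC)cccc1OCOC
F3 | step 3 | 1,3-bis(methoxymethoxy)-2-(3-methylbut-2-en-1-yl)benzene | COCOc1cccc(OCOC)c1CC=C(C)C
F4 | step 3 | [2,4-bis(methoxymethoxy)-3-(3-methylbut-2-en-1-yl)phenyl]lithium | [Li]c1ccc(OCOC)c(CC=C(C)C)c1OCOC
F5 | step 3 | 1-iodo-2,4-bis(methoxymethoxy)-3-(3-methylbut-2-en-1-yl)benzene | COCOc1ccc(I)c(OCOC)c1CC=C(C)C
F6 | step 9 | 2-[2,4-bis(methoxymethoxy)-3-(3-methylbut-2-en-1-yl)phenyl]acetaldehyde | COCOc1ccc(CC=O)c(OCOC)c1CC=C(C)C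
F7 | step 9 | dichloro[2,4,6-tris(methoxymethoxy)-3,5-bis(3-methylbut-2-en-1-yl)phenyl]cerium | Cl[Ce](Cl)c1c(OCOC)c(CC=C(C)C)c(OCOC)c(CC=C(C)C)c1OCOC
F8 | step 9 | racemic 2-[2,4-bis(methoxymethoxy)-3-(3-methylbut-2-en-1-yl)phenyl]-1-[2,4,6-tris(methoxymethoxy)-3,5-bis(3-methylbut-2-en-1-yl)phenyl]ethan-1-ol | COCOc1ccc(CC(O)c2c(OCOC)c(CC=C(C)C)c(OCOC)c(CC=C(C)C)c2OCOC)c(OCOC)c1CC=C(C)C
F9 | step 11 | 2-[2,4-dihydroxy-3-(3-methylbut-2-en-1-yl)phenyl]-1-[2,4,6-trihydroxy-3,5-bis(3-methylbut-2-en-1-yl)phenyl]ethan-1-one | CC(C)=CCc1c(O)ccc(CC(=O)c2c(O)c(CC=C(C)C)c(O)c(CC=C(C)C)c2O)c1O
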